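**Plan**

Cembrane numbering: ring carbons C1–C14; lactone O–C16(=O)–C15(C17)–C1–C2–C3; C18 on C4, C19 = methylidene on C8, C20 on C12. The 14-membered carbocycle and the δ-lactone share C1–C2–C3, so C1–C2 lies in both rings. The strip O–C3–C2–C1 next to the C4 tertiary carbinol is the retron of a 3,5-bridged 2-isoxazoline, made from a C1 nitrile oxide and a linalool-type vinyl carbinol C2=C3–C4.
Retrosynthesis: remove the C11/C12 epoxide oxygen, C15–C17 and the hydrogen on C1. Then remove C1=C15 and C16–O (the two lactone carbons). Place a temporary nitrogen between C1 and the C3 oxygen, and cut C1–C2 and O–C3 together. This opens both rings to an acyclic aldoxime, which is cut further at C7–C8 and C10–C11.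
Forward: the chain is joined at C10–C11 (Negishi) and C7–C8 (alkenyllithium plus aldehyde). One intramolecular nitrile oxide cycloaddition closes the carbocycle and the isoxazoline. N–O cleavage leaves the oxygen on C3. The lactone is built on that oxygen (ketenylidene ylide, hydride to C1, methyl to C15), and the epoxide comes last.
Stereochemistry: C4 from Sharpless epoxidation of geraniol (via (S)-linalool); C7 from CBS reduction; C3 from C4 in the cycloaddition; C1 from C3 and the bridge; C15 from C1; C11/C12 from the ent-Shi ketone.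

Key step: step 17

Remark on the chemistry: the target is read as (1R,3R,4S,7R,11S,12S,15S). (S)-Linalool of reliable enantiopurity is assumed not to be purchasable and is made from geraniol. Acyclic compounds 17–25 carry the atom numbers of the ring they give (C1 = oxygenated chain end, C2=C3 = vinyl group).

**Route**

Step 1
Reactants: 1 geraniol
Product: 2 (2S,3S)-2,3-epoxygeraniol
Conditions: Ti(OiPr)4 (5 mol%), L-(+)-diethyl tartrate (7 mol%), t-BuOOH, 4 Å MS, CH2Cl2, −20 °C
Reagents that add atoms: tert-butyl hydroperoxide, CC(C)(C)OO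
Why: Katsuki–Sharpless asymmetric epoxidation, in which the allylic hydroxyl binds titanium so that only the 2,3-alkene reacts and the L-tartrate should deliver oxygen to the face giving the 2S,3S epoxide, whose quaternary carbon becomes C4.

Step 2
Reactants: 2 (2S,3S)-2,3-epoxygeraniol
Product: 3 (2S,3R)-3-(iodomethyl)-2-methyl-2-(4-methylpent-3-enyl)oxirane
Conditions: I2, PPh3, imidazole, THF, 0 °C
Reagents that add atoms: iodine, II
Why: Garegg–Samuelsson (Appel-type) iodination of the primary alcohol runs under near-neutral conditions that leave the epoxide and both of its centres untouched (only the CIP label of the CH carbon changes).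

Step 3
Reactants: 3 (2S,3R)-3-(iodomethyl)-2-methyl-2-(4-methylpent-3-enyl)oxirane
Product: 4 (S)-linalool
Conditions: Zn dust, EtOH, reflux
Reagents that add atoms: none
Why: Reductive β-elimination (zinc insertion into C–I, then opening of the neighbouring epoxide) gives the tertiary vinyl carbinol, and the C–O bond at the quaternary carbon is never broken, so its configuration is kept.

Step 4
Reactants: 4 (S)-linalool
Product: 5 (S)-linalool triethylsilyl ether
Conditions: TESOTf, 2,6-lutidine, CH2Cl2, −78 → 0 °C
Reagents that add atoms: triethylsilyl triflate, CC[Si](CC)(CC)OS(=O)(=O)C(F)(F)F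
Why: Silyl triflate silylation is the standard way to cap a hindered tertiary alcohol; the ether prevents lactol formation in step 5 and supplies the allylic alkoxy group used in step 17.

Step 5
Reactants: 5 (S)-linalool triethylsilyl ether
Product: 7 (S)-4-methyl-4-(triethylsilyloxy)hex-5-enal, via ozonide 6 (not isolated)
Conditions: O3 (1 equiv), CH2Cl2, −78 °C; then Me2S, −78 °C → rt
Reagents that add atoms: ozone, O=[O+][O-]
Why: Chemoselective ozonolysis, in which the electron-rich trisubstituted alkene should consume one equivalent of ozone well ahead of the monosubstituted vinyl group on a quaternary carbon.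

Step 6
Reactants: 8 pent-4-yn-1-ol
Product: 10 (E)-5-iodo-4-methylpent-4-en-1-ol, via alkenylalane 9 (not isolated)
Conditions: AlMe3 (3 equiv), Cp2ZrCl2 (25 mol%), CH2Cl2, 0 °C → rt; then I2, THF, −30 °C
Reagents that add atoms: trimethylaluminium, C[Al](C)C; iodine, II
Why: Negishi zirconium-catalysed carboalumination adds methyl and aluminium syn with aluminium on the terminal carbon, and iodinolysis with retention fixes the E geometry of the later C11=C12 alkene.

Step 7
Reactants: 10 (E)-5-iodo-4-methylpent-4-en-1-ol
Product: 11 (E)-5-iodo-4-methylpent-4-enyl 4-methoxybenzyl ether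
Conditions: NaH, PMBCl, Bu4NI (cat.), THF/DMF, 0 °C → rt
Reagents that add atoms: 4-methoxybenzyl chloride, COc1ccc(CCl)cc1
Why: Williamson etherification gives a C1 protecting group that survives organolithium, borane and silylation steps and can be removed oxidatively beside two silyl ethers.

Step 8
Reactants: 12 3-bromobut-3-en-1-ol
Product: 13 2-bromo-4-iodobut-1-ene
Conditions: I2, PPh3, imidazole, CH2Cl2, 0 °C
Reagents that add atoms: iodine, II
Why: Garegg–Samuelsson iodination converts the primary alcohol into the alkyl iodide without touching the alkenyl bromide.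

Step 9
Reactants: 13 2-bromo-4-iodobut-1-ene; 11 (E)-5-iodo-4-methylpent-4-enyl 4-methoxybenzyl ether
Product: 15 (E)-2-bromo-9-(4-methoxybenzyloxy)-6-methylnona-1,5-diene, via organozinc iodide 14 (not isolated)
Conditions: 13, Zn dust, LiCl, THF, rt; then 11, Pd(PPh3)4 (5 mol%), THF, rt
Reagents that add atoms: none
Why: Negishi sp3–sp2 coupling forms C10–C11 with retention of alkene geometry, because zinc inserts only into the alkyl C–I bond and zerovalent palladium adds to the alkenyl iodide of 11 much faster than to a 1,1-disubstituted alkenyl bromide.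

Step 10
Reactants: 15 (E)-2-bromo-9-(4-methoxybenzyloxy)-6-methylnona-1,5-diene; 7 (S)-4-methyl-4-(triethylsilyloxy)hex-5-enal
Product: 17 acyclic C7 carbinol (4S,11E; both C7 epimers), via alkenyllithium 16 (not isolated)
Conditions: 15, t-BuLi (2.1 equiv), Et2O, −78 °C; then 7, −78 °C
Reagents that add atoms: none
Why: Bromine–lithium exchange and 1,2-addition of the alkenyllithium to the aldehyde join C7–C8 and install the C8 methylidene; the new carbinol centre forms without control and is erased in step 11.

Step 11
Reactants: 17 acyclic C7 carbinol (both C7 epimers)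
Product: 18 acyclic C7 enone (4S,11E)
Conditions: Dess–Martin periodinane, pyridine, CH2Cl2, 0 °C → rt
Reagents that add atoms: none
Why: Dess–Martin oxidation of the allylic alcohol under buffered conditions gives the 2-substituted enone without disturbing the silyl ether, the PMB ether or the alkenes.

Step 12
Reactants: 18 acyclic C7 enone
Product: 19 acyclic (7R)-allylic alcohol (4S,7R,11E)
Conditions: (S)-2-methyl-CBS-oxazaborolidine (20 mol%), catecholborane, toluene, −78 °C
Reagents that add atoms: none
Why: Corey–Bakshi–Shibata reduction, in which the ketone binds the catalyst boron anti to its larger 1-substituted vinyl arm so that the (S)-catalyst should give the 7R alcohol, while catecholborane at −78 °C does not hydroborate the alkenes.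

Step 13
Reactants: 19 acyclic (7R)-allylic alcohol
Product: 20 C7 tert-butyldimethylsilyl ether of 19
Conditions: TBSCl, imidazole, DMF, rt
Reagents that add atoms: tert-butyldimethylsilyl chloride, CC(C)(C)[Si](C)(C)Cl
Why: Standard silylation masks the only free hydroxyl before the C1 terminus is oxidised and adds bulk next to the C8 methylidene.

Step 14
Reactants: 20 C7 tert-butyldimethylsilyl ether
Product: 21 acyclic C1 primary alcohol (4S,7R,11E)
Conditions: DDQ, CH2Cl2/pH 7 phosphate buffer, 0 °C
Reagents that add atoms: none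
Why: Oxidative PMB cleavage by hydride abstraction from the electron-rich benzylic position is orthogonal to both silyl ethers and to unconjugated alkenes.

Step 15
Reactants: 21 acyclic C1 primary alcohol
Product: 22 acyclic C1 aldehyde
Conditions: Dess–Martin periodinane, pyridine, CH2Cl2, 0 °C → rt
Reagents that add atoms: none
Why: Dess–Martin oxidation stops cleanly at the aldehyde.

Step 16
Reactants: 22 acyclic C1 aldehyde
Product: 23 acyclic C1 aldoxime (E/Z at C=N immaterial)
Conditions: NH2OH·HCl, NaOAc, EtOH, rt
Reagents that add atoms: hydroxylamine hydrochloride, NO.Cl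
Why: Oxime condensation under acetate buffer brings in the nitrogen of the temporary ring and the oxygen atom that will end as the lactone ring oxygen.

Step 17
Reactants: 23 acyclic C1 aldoxime
Product: 26 macrocyclic 2-isoxazoline (3R,4S,7R,11E), via hydroximoyl chloride 24 (not isolated), via nitrile oxide 25 (not isolated)
Conditions: NCS, pyridine (cat.), CHCl3, rt; then syringe-pump addition (20 h) into Et3N, CH2Cl2 (final ca. 1 mM), 40 °C
Reagents that add atoms: none
Why: Chlorination of the aldoxime and slow dehydrochlorination release nitrile oxide 25 at high dilution, and its concerted suprafacial [3+2] cycloaddition to the C2=C3 vinyl group makes C1–C2 and O–C3 in one transition state; this is the intramolecular nitrile oxide–olefin cycloaddition, a reaction type known for twelve- to sixteen-membered rings. The five-membered isoxazoline closes as the [3+2] ring, and the 14-membered carbocycle closes in the bridged 3,5-sense (14-endo, nitrile oxide carbon on the terminal CH2), because an eleven-atom tether lets the intrinsic regiochemistry of a monosubstituted alkene operate (oxygen to the substituted carbon) and the quaternary C4 blocks C–C bonding at C3. The only new stereocentre, C3, is controlled by C4: in the inside-alkoxy transition state the C4–OTES bond lies inside, the C5 chain anti to the incoming oxygen and the smaller C18 methyl outside, which should expose the face giving the 3R,4S (anti) arrangement. Chemoselectivity among three alkenes is secured by the substrate: C11=C12 is trisubstituted and only two methylenes from C1, so its adduct would be a bridgehead imine in a bicyclo[2.2.1] frame, and addition to the C8 methylidene would need a nine-membered ring holding an E alkene. Furoxan formation is second order in 25 and is held back by the slow addition. The C=N and N–O bonds of the new ring are absent from the target and are cleaved in step 18, whereas the oxygen stays on C3 and becomes the lactone ring oxygen.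

Step 18
Reactants: 26 macrocyclic 2-isoxazoline
Product: 28 macrocyclic β-hydroxy ketone (C1 ketone and C3 hydroxyl; 3R,4S,7R,11E), via hydroxy imine 27 (not isolated)
Conditions: SmI2 (2.5 equiv), THF, 0 °C; then B(OH)3, MeOH/H2O, rt
Reagents that add atoms: water, O
Why: Single-electron reductive N–O cleavage followed by boric-acid-buffered imine hydrolysis unmasks the aldol-type array without touching the alkenes, the silyl ethers, the C3 centre or the C3–O bond made in step 17.

Step 19
Reactants: 28 macrocyclic β-hydroxy ketone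
Product: 30 bridged α,β-unsaturated δ-lactone (C1=C15; 3R,4S,7R,11E), via ester ylide 29 (not isolated)
Conditions: Ph3P=C=C=O, toluene, 110 °C
Reagents that add atoms: (triphenylphosphoranylidene)ketene, O=C=C=P(c1ccccc1)(c1ccccc1)c1ccccc1
Why: Tandem addition–intramolecular Wittig olefination with the Bestmann ylide, in which the only free hydroxyl (C3) adds to the cumulated ylide and the ester ylide closes on the C1 ketone through a six-membered transition state under neutral conditions.

Step 20
Reactants: 30 bridged α,β-unsaturated δ-lactone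
Product: 31 bridged saturated δ-lactone (1R,3R,4S,7R,11E)
Conditions: Cu(OAc)2·H2O (5 mol%), 1,2-bis(diphenylphosphino)benzene (5 mol%), (EtO)2MeSiH, t-BuOH, toluene, rt
Reagents that add atoms: none
Why: Copper hydride conjugate reduction, known for β,β-disubstituted unsaturated lactones, should deliver hydride to C1 axially and from the face opposite to the C4 substituent on C3 and the eleven-atom bridge hanging from it, which places C14 cis to C4 (1R) and leaves isolated alkenes alone.

Step 21
Reactants: 31 bridged saturated δ-lactone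
Product: 33 bridged α-methyl δ-lactone (1R,3R,4S,7R,15S,11E), via lithium enolate 32 (not isolated)
Conditions: LiN(iPr)2 (1.2 equiv), THF, −78 °C; then MeI, DMPU, −78 → −40 °C
Reagents that add atoms: iodomethane, CI
Why: Lactone enolate alkylation should occur anti to the C14 branch on the neighbouring C1 and give the trans C1/C15, all-equatorial lactone, which is also the thermodynamic epimer, so later base contact cannot scramble it.

Step 22
Reactants: 33 bridged α-methyl δ-lactone
Product: 34 (11S,12S)-epoxide of 33 (bis-silyl ether of the target)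
Conditions: ent-Shi ketone (L-fructose series, from L-sorbose, 30 mol%), Oxone (2KHSO5·KHSO4·K2SO4), K2CO3, Bu4NHSO4, MeCN/CH2(OMe)2–aq. Na2B4O7 buffer, 0 °C
Reagents that add atoms: potassium peroxymonosulfate, [K+].[O-]S(=O)(=O)OO
Why: Shi asymmetric epoxidation (chiral dioxirane, spiro transition state) should pick the electron-rich trisubstituted E alkene C11=C12 over the hindered 1,1-disubstituted methylidene next to OTBS, and the L-series ketone gives S,S epoxides where the D-fructose ketone gives R,R.

Step 23
Reactants: 34 (11S,12S)-epoxide bis-silyl ether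
Product: 35 target CNP0262409.1
Conditions: Bu4NF, AcOH, THF, 0 °C → rt
Reagents that add atoms: none
Why: Acetic-acid-buffered fluoride desilylation frees the C4 and C7 hydroxyls while keeping the alkoxide concentration low, so that the epoxide, the lactone and the C15 centre should persist.

**Compound list**

1 | geraniol | CC(C)=CCC/C(C)=C/CO | starting material
2 | (2S,3S)-2,3-epoxygeraniol | OC[C@@H]1O[C@@]1(C)CCC=C(C)C | intermediate
3 | (2S,3R)-3-(iodomethyl)-2-methyl-2-(4-methylpent-3-enyl)oxirane | IC[C@@H]1O[C@@]1(C)CCC=C(C)C | intermediate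
4 | (S)-linalool | C=C[C@@](C)(O)CCC=C(C)C | intermediate
5 | (S)-linalool triethylsilyl ether | C=C[C@@](C)(O[Si](CC)(CC)CC)CCC=C(C)C | intermediate
6 | ozonide (1,2,4-trioxolane) of the trisubstituted alkene of 5 | C=C[C@@](C)(O[Si](CC)(CC)CC)CCC1OOC(C)(C)O1 | intermediate
7 | (S)-4-methyl-4-(triethylsilyloxy)hex-5-enal | C=C[C@@](C)(O[Si](CC)(CC)CC)CCC=O | intermediate
8 | pent-4-yn-1-ol | C#CCCCO | starting material
9 | (E)-alkenyl(dimethyl)alane, O-dimethylaluminium alkoxide | C[Al](C)OCCC/C(C)=C/[Al](C)C | intermediate
10 | (E)-5-iodo-4-methylpent-4-en-1-ol | OCCC/C(C)=C/I | intermediate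
11 | (E)-5-iodo-4-methylpent-4-enyl 4-methoxybenzyl ether | COc1ccc(COCCC/C(C)=C/I)cc1 | intermediate
12 | 3-bromobut-3-en-1-ol | C=C(Br)CCO | starting material
13 | 2-bromo-4-iodobut-1-ene | C=C(Br)CCI | intermediate
14 | (3-bromobut-3-enyl)zinc iodide | C=C(Br)CC[Zn]I | intermediate
15 | (E)-2-bromo-9-(4-methoxybenzyloxy)-6-methylnona-1,5-diene | C=C(Br)CC/C=C(\C)CCCOCc1ccc(OC)cc1 | intermediate
16 | alkenyllithium from 15 (Li in place of Br) | [Li]C(=C)CC/C=C(\C)CCCOCc1ccc(OC)cc1 | intermediate
17 | (3S,10E)-14-(4-methoxybenzyloxy)-3,11-dimethyl-7-methylidene-3-(triethylsilyloxy)tetradeca-1,10-dien-6-ol, both carbinol epimers | C=C[C@@](C)(O[Si](CC)(CC)CC)CCC(O)C(=C)CC/C=C(\C)CCCOCc1ccc(OC)cc1 | intermediate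
18 | the corresponding 6-one (C7 enone in cembrane numbering) | C=C[C@@](C)(O[Si](CC)(CC)CC)CCC(=O)C(=C)CC/C=C(\C)CCCOCc1ccc(OC)cc1 | intermediate
19 | (3S,6R,10E)-alcohol (4S,7R in cembrane numbering) | C=C[C@@](C)(O[Si](CC)(CC)CC)CC[C@@H](O)C(=C)CC/C=C(\C)CCCOCc1ccc(OC)cc1 | intermediate
20 | tert-butyldimethylsilyl ether of 19 | C=C[C@@](C)(O[Si](CC)(CC)CC)CC[C@@H](O[Si](C)(C)C(C)(C)C)C(=C)CC/C=C(\C)CCCOCc1ccc(OC)cc1 | intermediate
21 | (4E,9R,12S)-9-(tert-butyldimethylsilyloxy)-4,12-dimethyl-8-methylidene-12-(triethylsilyloxy)tetradeca-4,13-dien-1-ol | C=C[C@@](C)(O[Si](CC)(CC)CC)CC[C@@H](O[Si](C)(C)C(C)(C)C)C(=C)CC/C=C(\C)CCCO | intermediate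
22 | the corresponding aldehyde | C=C[C@@](C)(O[Si](CC)(CC)CC)CC[C@@H](O[Si](C)(C)C(C)(C)C)C(=C)CC/C=C(\C)CCC=O | intermediate
23 | the corresponding aldoxime | C=C[C@@](C)(O[Si](CC)(CC)CC)CC[C@@H](O[Si](C)(C)C(C)(C)C)C(=C)CC/C=C(\C)CCC=NO | intermediate
24 | the corresponding hydroximoyl chloride | C=C[C@@](C)(O[Si](CC)(CC)CC)CC[C@@H](O[Si](C)(C)C(C)(C)C)C(=C)CC/C=C(\C)CCC(Cl)=NO | intermediate
25 | the corresponding nitrile oxide | C=C[C@@](C)(O[Si](CC)(CC)CC)CC[C@@H](O[Si](C)(C)C(C)(C)C)C(=C)CC/C=C(\C)CCC#[N+][O-] | intermediate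
26 | 14-membered carbocycle bridged by C1=N–O–C3 (2-isoxazoline); C4 OTES, C7 OTBS, C8 methylidene; 3R,4S,7R,11E | C=C1CC/C=C(\C)CCC2=NO[C@H](C2)[C@@](C)(O[Si](CC)(CC)CC)CC[C@H]1O[Si](C)(C)C(C)(C)C | intermediate
27 | macrocyclic C1 imine, C3 alcohol | C=C1CC/C=C(\C)CCC(=N)C[C@@H](O)[C@@](C)(O[Si](CC)(CC)CC)CC[C@H]1O[Si](C)(C)C(C)(C)C | intermediate
28 | macrocyclic C1 ketone, C3 alcohol (3R,4S,7R,11E) | C=C1CC/C=C(\C)CCC(=O)C[C@@H](O)[C@@](C)(O[Si](CC)(CC)CC)CC[C@H]1O[Si](C)(C)C(C)(C)C | intermediate
29 | C3 (triphenylphosphoranylidene)acetate of 28 | C=C1CC/C=C(\C)CCC(=O)C[C@@H](OC(=O)C=P(c2ccccc2)(c2ccccc2)c2ccccc2)[C@@](C)(O[Si](CC)(CC)CC)CC[C@H]1O[Si](C)(C)C(C)(C)C | intermediate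
30 | bridged 5,6-dihydropyran-2-one (C1=C15, C16 carbonyl, O on C3) | C=C1CC/C=C(\C)CCC2=CC(=O)O[C@H](C2)[C@@](C)(O[Si](CC)(CC)CC)CC[C@H]1O[Si](C)(C)C(C)(C)C | intermediate
31 | bridged δ-lactone, C15 unsubstituted (1R,3R,4S,7R,11E) | C=C1CC/C=C(\C)CC[C@@H]2C[C@@H](OC(=O)C2)[C@@](C)(O[Si](CC)(CC)CC)CC[C@H]1O[Si](C)(C)C(C)(C)C | intermediate
32 | lithium enolate of 31 | [Li+].C=C1CC/C=C(\C)CC[C@@H]2C[C@@H](OC([O-])=C2)[C@@](C)(O[Si](CC)(CC)CC)CC[C@H]1O[Si](C)(C)C(C)(C)C | intermediate
33 | bridged α-methyl δ-lactone (1R,3R,4S,7R,15S,11E) | C=C1CC/C=C(\C)CC[C@@H]2C[C@@H](OC(=O)[C@H]2C)[C@@](C)(O[Si](CC)(CC)CC)CC[C@H]1O[Si](C)(C)C(C)(C)C | intermediate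
34 | (11S,12S)-epoxide of 33 | C=C1CC[C@@H]2O[C@@]2(C)CC[C@@H]2C[C@@H](OC(=O)[C@H]2C)[C@@](C)(O[Si](CC)(CC)CC)CC[C@H]1O[Si](C)(C)C(C)(C)C | intermediate
35 | CNP0262409.1, (1R,3R,4S,7R,11S,12S,15S)-11,12-epoxy-4,7-dihydroxycembr-8(19)-en-16,3-olide | C=C1CC[C@@H]2O[C@@]2(C)CC[C@@H]2C[C@@H](OC(=O)[C@H]2C)[C@@](C)(O)CC[C@H]1O | target

**Step count**

Total steps: 23.
Longest linear sequence: 19 (steps 1–5, then 10–23).

**Steps most likely to fail**

**Step 17.** Second-order furoxan formation and intermolecular cycloaddition may outrun closure of the 14-membered ring. The transition state may also distinguish poorly between the C18 methyl and the C5 chain on C4, which would mean poor facial selectivity at C3.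

The fallback takes the ring closure away from the cycloaddition. It sets out from 15 and 7 and comes back at 26.
- DDQ frees (E)-8-bromo-4-methylnona-4,8-dien-1-ol F1 from 15.
- Dess–Martin oxidation gives (E)-8-bromo-4-methylnona-4,8-dienal F2, and NH2OH·HCl/NaOAc gives its oxime F3.
- Aqueous NaOCl/CH2Cl2 turns F3 into the bromodienyl nitrile oxide F4 in the presence of an excess of 7. Intermolecular cycloaddition then gives the isoxazoline aldehyde F5, whose C3 epimers can be separated on a small molecule.
- An intramolecular Nozaki–Hiyama–Kishi reaction (CrCl2, NiCl2 cat., DMSO/THF, high dilution) closes C7–C8 to the macrocyclic allylic alcohol F6.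
- Dess–Martin oxidation gives the macrocyclic enone F7, and CBS reduction as in step 12 gives the (7R)-alcohol F8.
- TBSCl/imidazole delivers 26.

**Step 22.** The macrocycle may present only one face of C11=C12 to any external oxidant and so override the catalyst, giving poor or reversed facial selectivity. The lactone may also hydrolyse slowly in the basic buffer.

The fallback reverses the facial outcome by changing the mechanism. It sets out from 33 and comes back at 34. NBS in THF/H2O at 0 °C forms the bromonium ion on the exposed face, and water opens it anti at the tertiary C12 to give the (11R,12S)-11-bromo-12-hydroxy compound F9. DBU in CH2Cl2 then closes the epoxide with inversion at C11. The oxygen therefore ends on the face opposite to the one reached by direct oxygen transfer.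

**Step 19.** Three processes may cost material:
- slow addition of the hindered C3 hydroxyl to the cumulated ylide;
- a sluggish Wittig reaction of a stabilised ylide with a dialkyl ketone;
- β-elimination of the acyloxy group at 110 °C.

The fallback replaces the olefination by an organosamarium addition. It sets out from 28 and comes back at 30. Bromoacetyl bromide/pyridine gives the C3 bromoacetate F10. SmI2 in THF at −78 °C effects an intramolecular Reformatsky reaction to the β-hydroxy δ-lactone F11, whose C1 carbinol configuration is immaterial. Ac2O/DMAP/Et3N gives the tertiary acetate F12, and DBU removes acetic acid by E1cB elimination to give 30.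

**Further compounds**

F1 | step 17 | (E)-8-bromo-4-methylnona-4,8-dien-1-ol | C=C(Br)CC/C=C(\C)CCCO
F2 | step 17 | (E)-8-bromo-4-methylnona-4,8-dienal | C=C(Br)CC/C=C(\C)CCC=O
F3 | step 17 | (E)-8-bromo-4-methylnona-4,8-dienal oxime | C=C(Br)CC/C=C(\C)CCC=NO
F4 | step 17 | (E)-8-bromo-4-methylnona-4,8-dienenitrile oxide | C=C(Br)CC/C=C(\C)CCC#[N+][O-]
F5 | step 17 | (S)-4-[(R)-3-((E)-7-bromo-3-methylocta-3,7-dienyl)-4,5-dihydroisoxazol-5-yl]-4-(triethylsilyloxy)pentanal | C=C(Br)CC/C=C(\C)CCC1=NO[C@H](C1)[C@@](C)(O[Si](CC)(CC)CC)CCC=O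
F6 | step 17 | macrocyclic isoxazoline with free C7 hydroxyl, both C7 epimers | C=C1CC/C=C(\C)CCC2=NO[C@H](C2)[C@@](C)(O[Si](CC)(CC)CC)CCC1O
F7 | step 17 | macrocyclic isoxazoline C7 enone | C=C1CC/C=C(\C)CCC2=NO[C@H](C2)[C@@](C)(O[Si](CC)(CC)CC)CCC1=O
F8 | step 17 | macrocyclic isoxazoline (7R)-alcohol | C=C1CC/C=C(\C)CCC2=NO[C@H](C2)[C@@](C)(O[Si](CC)(CC)CC)CC[C@H]1O
F9 | step 22 | (11R,12S)-11-bromo-12-hydroxy derivative of 33 | C=C1CC[C@@H](Br)[C@@](C)(O)CC[C@@H]2C[C@@H](OC(=O)[C@H]2C)[C@@](C)(O[Si](CC)(CC)CC)CC[C@H]1O[Si](C)(C)C(C)(C)C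
F10 | step 19 | C3 bromoacetate of 28 | C=C1CC/C=C(\C)CCC(=O)C[C@@H](OC(=O)CBr)[C@@](C)(O[Si](CC)(CC)CC)CC[C@H]1O[Si](C)(C)C(C)(C)C
F11 | step 19 | bridged β-hydroxy δ-lactone (tertiary C1 hydroxyl, configuration at C1 open) | C=C1CC/C=C(\C)CCC2(O)CC(=O)O[C@H](C2)[C@@](C)(O[Si](CC)(CC)CC)CC[C@H]1O[Si](C)(C)C(C)(C)C
F12 | step 19 | C1 acetate of F11 | C=C1CC/C=C(\C)CCC2(OC(C)=O)CC(=O)O[C@H](C2)[C@@](C)(O[Si](CC)(CC)CC)CC[C@H]1O[Si](C)(C)C(C)(C)C
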